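If you want to know what a flask makes in 8.0 min, first find the one concentration that sets the order of the rate. In these three flasks, which differ in free catalyst, I expect it to be the dissolved partner.

| setting | midnight | winter | dusk |
|---|---|---|---|
| starting material | 20 mM (fed, over 6.0 min) | 20 mM (fed, over 6.0 min) | 20 mM (fed, over 6.0 min) |
| solid reagent | 60.0 mM | 60.0 mM | 60.0 mM |
| free catalyst | 0.060 mM | 0.20 mM | 0.60 mM |
| time | 8.0 min | 8.0 min | 8.0 min |
| remark | the fed solution adds 0.10 times the starting volume | the fed solution adds 0.10 times the starting volume | the fed solution adds 0.10 times the starting volume |

    partner + free catalyst ⇌ catalyst intermediate A (K1 = 88 M⁻¹, k1 = 1100 M⁻¹ s⁻¹)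
    catalyst intermediate A → catalyst intermediate B (k2 = 0.86 s⁻¹)
    starting material + catalyst intermediate B → catalyst intermediate C (k3 = 130 M⁻¹ s⁻¹)
    catalyst intermediate C → free catalyst + target (k4 = 2.3 s⁻¹)
    solid reagent ⇌ partner, rate k5*(cs5 - [partner]) while solid is left; crystals form when [partner] > cs5 (cs5 = 2.2 mM, k5 = 0.0015 s⁻¹)

- charges are per starting volume, the dose included; the dosed solution carries all of it
- as a solid, counted per litre of solution: solid reagent
- at the start none of the solid reagent is in solution
- "hardly changes" means that all values lie within two and a half points (for a concentration: within two and a half percent of the largest)
- run time (midnight): 8.0 min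

- amount of target at the end, in percent of the starting material charged for midnight, winter, dusk, in this order
- the course of these numbers from the first flask to the last (falls, then rises / falls all the way / rises, then falls / hardly changes / rises all the way)

Start with the solid. The partner begins at zero, so dissolution brings at most 0.198 mM min⁻¹ per litre of solution. The feed makes the solution grow, and its volume averaged over the run is 1.06 times the starting volume, so that rate held over the run is 8.42% of the starting material charged. This is my ceiling.

The first setting is the feed. It delivers 3.33 mM min⁻¹, far more than the partner's 0.198 mM min⁻¹, so spreading the starting material over 6.0 min should hardly move the target.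

The second setting is the catalyst. Intermediate A falls back at 12.5 s⁻¹ and goes on at 0.86 s⁻¹, faster back than on, so just 6.44% of its formations count. Hence the quantity to carry, the capture constant: the pseudo-first-order rate constant at which dissolved partner is lost for good, which is the step 1 rate constant times free catalyst times that share. For midnight it is 0.00425 s⁻¹.

I count the catalyst as free, its resting state. Capture then competes with the dissolution coefficient 0.0015 s⁻¹. Their sum gives a relaxation time, the time to reach a steady partner level, and that level is the supply times this time. The target is the ceiling, times capture's part of that sum, times the part of the run left after one relaxation time.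

| Flask | Capture constant | Relaxation time | Partner level | Target, my reckoning |
|---|---|---|---|---|
| midnight | 0.00425 s⁻¹ | 2.90 min | 0.574 mM | 3.97% |
| winter | 0.0142 s⁻¹ | 1.06 min | 0.211 mM | 6.60% |
| dusk | 0.0425 s⁻¹ | 0.379 min | 0.0750 mM | 7.74% |

So I commit to a rise all the way, with the second step smaller than the first.

The forecast gives 3.9%, 6.5% and 7.7%, and says the row rises all the way. Its ground: “More catalyst keeps dissolved partner lower and converts more of it”. Its dusk figure stands just below mine.

The simulation gives 3.70%, 6.34% and 7.63%: the row rises all the way.

The gradual adding makes no difference to the midnight target, and the local order in free catalyst there is 0.63. In midnight the capture constant 0.00425 s⁻¹ stands against the dissolution coefficient 0.0015 s⁻¹, a ratio of 2.83 that gives a partner level of 0.574 mM, and the midnight flask holds 0.578 mM at 8.00 min. In dusk the ratio is 28.3, the level comes to 0.0750 mM, and the dusk flask holds 0.0832 mM at 8.00 min.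

The numbers are made up; what happens was integrated by code.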